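40 min is my time of reading for Thursday's flask at 25 °C and Friday's at 45 °C, where free enzyme turns starting material into target.

| flask | starting material | free enzyme | temperature | remark | time |
|---|---|---|---|---|---|
| beta | 0.11 M | 32 µM | 20 °C | run made earlier |  |
| eta | 0.24 M | 32 µM | 35 °C | run made earlier |  |
| Friday's | 0.16 M | 32 µM | 45 °C |  | 40 min |
| Thursday's | 0.16 M | 32 µM | 25 °C |  | 40 min |

- beta (time / min: starting material / %, target / %): 2.50: 5, 97; 4.00: 1, 100; 8.00: 0, 100; 12.0: 0, 99; 20.0: 1, 100; 30.0: 1, 100
- eta (time / min: starting material / %, target / %): 1.33: 14, 83; 4.00: 1, 98; 8.00: 0, 99; 12.0: 0, 99; 15.0: 0, 100; 20.0: 0, 99

(scatter of a reading: 1.5 percentage points)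



- which of these there is most of at the end, counted by the starting material in it, Friday's (target / starting material)
- which of these there is most of at the end, counted by the starting material in it, Thursday's (target / starting material)
- final amount of the leader among these, as a percentage of the starting material charged, in Friday's
- final amount of the leader among these, as a percentage of the starting material charged, in Thursday's

I work in powers of ten. My quantity is the decade time τ, the minutes of working free enzyme that cut the starting material tenfold, read as a pseudo-first-order fall. The eta run has 14% left at 1.33 min, which is 0.854 decades, so τ = 1.56 min, a reading with its scatter. The beta run, at its own charge and temperature, reads 1.92 min.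

The bench rule says a flask is finished after two decades, which is 3.12 min. 40 min offers 25.6 decades, so by the rule both flasks finish. But decades pass only during w, the working time of the free enzyme, and the decades gained are w/τ. The eta run vouches for w up to 4.00 min at 35 °C, with 1% left, and 40 min is ten times that span.

Thursday's 25 °C lies between the two runs, so I expect Thursday's to finish as target. Friday's 45 °C lies above both, so the rule stops there. With the eta run's τ carried over unchanged, target leads in Friday's once w passes 0.469 min. I name target and leave Friday's yield open.

The forecast gives target at 99.5% for Thursday's and target at 96% for Friday's, noting that “the enzyme may denature quickly”. Where I leave Friday's yield open, it names one.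

Thursday's flask gives target at 100%. Friday's flask gives target at 66.1%, 30 percentage points under the forecast.

    free enzyme → unfolded enzyme (k = 8.50 × 10⁻⁵ /s, Ea = 244 kJ/mol)
    starting material + free enzyme → target + free enzyme, rate k2*[starting material]*[free enzyme]/(1 + ([starting material]/Km2) + ([starting material]/Ksi2)^2) (0.230 M, 0.140 M, k = 1100 /M/s, Ea = 36.0 kJ/mol)
    (constants at 25 °C)

Friday's 34% of starting material left is 0.469 decades, so with the eta run's τ unchanged its w reckons at 0.732 min, past the border. The neighbour, a flask like Thursday's kept at 50 °C, keeps 79%, which is 0.102 decades, so on the same τ its w reckons at 0.160 min, short of the border. In that neighbour starting material leads, and target ends at 21.0%.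

The readings were computed for substances that don't exist; scatter was added.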